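**Assumption:** the target has no stereocentre and no stereogenic double bond, so it is achiral and needs no enantioselective step; the cyclohexanedione intermediates are used as stereoisomer mixtures that are erased on aromatisation.
**Naming note:** benzoates are numbered from the carbon bearing the carboxyl group (C1); ring A is the acyl (resorcylic) ring, ring B the phenol-ester ring.

## Retrosynthetic overview

1. Late chlorination at the only aromatic C–H, then debenzylation, then depside C–O disconnection give 2,4-bis(benzyloxy)-3,6-dimethylbenzoic acid and methyl 4-hydroxy-2-methoxy-3,5,6-trimethylbenzoate.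
2. Both aryl units trace back to one resorcylate, methyl 2,4-dihydroxy-3,6-dimethylbenzoate; ring B gains its C5 methyl by formylation/reduction and its 2-OMe by a protect–methylate–deprotect sequence.
3. Key C–C disconnection: the resorcylate ring comes from dimethyl malonate and (E)-hex-4-en-3-one by intermolecular Michael addition, Dieckmann (Claisen) closure and aromatisation.
4. Ring order: a single six-membered carbocycle is built once (dione, then arene) and serves as both ring A and ring B; no other ring is formed.

## Route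

**Step 1**
Reactants: 1 dimethyl malonate; 2 (E)-hex-4-en-3-one
Product: 4 methyl 3,6-dimethyl-2,4-dioxocyclohexane-1-carboxylate, via Michael adduct 3 (not isolated)
Conditions: NaOMe (1.1 equiv), MeOH, reflux; then 2 M HCl, 0 °C
Reagents that add atoms: none
Why: The malonate anion adds 1,4 to the enone (intermolecular Michael addition, the key C–C bond) and the ketone enolate then closes onto a malonate ester (Dieckmann-type Claisen condensation), the stable sodium enolate driving both equilibria; the new stereocentres form as a mixture that is erased in step 2.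

**Step 2**
Reactants: 4 methyl 3,6-dimethyl-2,4-dioxocyclohexane-1-carboxylate
Product: 7 methyl 2,4-dihydroxy-3,6-dimethylbenzoate, via C3-chloro dione 5 (not isolated), via C5-chloro dione 6 (not isolated)
Conditions: SO2Cl2 (1.0 equiv), CH2Cl2, 0 °C; evaporate; then DMF, conc. HCl (cat.), 110 °C
Reagents that add atoms: none
Why: Electrophilic α-chlorination of the enolised 1,3-dione, HCl-mediated shift of the chlorine to C5 and dehydrochlorination give a dienone that tautomerises to the resorcinol (halogenation–dehydrohalogenation aromatisation).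

**Step 3**
Reactants: 7 methyl 2,4-dihydroxy-3,6-dimethylbenzoate
Product: 9 methyl 5-formyl-2,4-dihydroxy-3,6-dimethylbenzoate, via alpha-chloro ether 8 (not isolated)
Conditions: Cl2CHOMe (1.5 equiv), TiCl4 (2.5 equiv), CH2Cl2, 0 °C to rt; then ice/1 M HCl
Reagents that add atoms: dichloromethyl methyl ether, COC(Cl)Cl (formyl carbon); water, O (formyl oxygen)
Why: Rieche formylation, in which the TiCl4-activated dichloromethyl ether attacks the only free ring position (C5, ortho to the 4-OH and para to the 2-OH) and aqueous work-up hydrolyses the α-chloro ether to the aldehyde.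

**Step 4**
Reactants: 9 methyl 5-formyl-2,4-dihydroxy-3,6-dimethylbenzoate
Product: 11 methyl 2,4-dihydroxy-3,5,6-trimethylbenzoate, via benzylic alcohol 10 (not isolated)
Conditions: Et3SiH (3 equiv), TFA/CH2Cl2 (1:4), 0 °C to rt
Reagents that add atoms: none
Why: Ionic hydrogenation, in which the protonated aldehyde and then the ortho/para-hydroxy-stabilised benzylic cation each accept hydride from the silane; no ring position is free, so no diarylmethane can form.

**Step 5**
Reactants: 11 methyl 2,4-dihydroxy-3,5,6-trimethylbenzoate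
Product: 12 methyl 4-(benzyloxy)-2-hydroxy-3,5,6-trimethylbenzoate
Conditions: BnBr (1.05 equiv), K2CO3 (1.2 equiv), acetone, reflux
Reagents that add atoms: benzyl bromide, BrCc1ccccc1
Why: Williamson etherification under weak base selects the 4-OH, because the 2-OH is hydrogen-bonded to the ester carbonyl and is far less acidic and nucleophilic.

**Step 6**
Reactants: 12 methyl 4-(benzyloxy)-2-hydroxy-3,5,6-trimethylbenzoate
Product: 13 methyl 4-(benzyloxy)-2-methoxy-3,5,6-trimethylbenzoate
Conditions: MeI (3 equiv), K2CO3 (3 equiv), DMF, 60 °C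
Reagents that add atoms: iodomethane, CI
Why: Williamson O-methylation of the remaining chelated phenol under more forcing conditions, with no other acidic site left in the molecule.

**Step 7**
Reactants: 13 methyl 4-(benzyloxy)-2-methoxy-3,5,6-trimethylbenzoate
Product: 14 methyl 4-hydroxy-2-methoxy-3,5,6-trimethylbenzoate
Conditions: H2 (1 atm), 10% Pd/C, EtOAc, rt
Reagents that add atoms: none
Why: Catalytic hydrogenolysis of the benzyl aryl ether frees the 4-OH, while the methyl ester and aryl methyl ether are inert.

**Step 8**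
Reactants: 7 methyl 2,4-dihydroxy-3,6-dimethylbenzoate
Product: 15 methyl 2,4-bis(benzyloxy)-3,6-dimethylbenzoate
Conditions: BnBr (2.5 equiv), K2CO3 (3 equiv), DMF, 80 °C
Reagents that add atoms: benzyl bromide, BrCc1ccccc1
Why: Exhaustive Williamson benzylation in hot DMF etherifies both the free and the chelated phenol, so the acid partner carries no nucleophilic OH in the coupling.

**Step 9**
Reactants: 15 methyl 2,4-bis(benzyloxy)-3,6-dimethylbenzoate
Product: 16 2,4-bis(benzyloxy)-3,6-dimethylbenzoic acid
Conditions: KOH (10 equiv), DMSO/H2O (4:1), 100 °C; then 2 M HCl, 0 °C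
Reagents that add atoms: potassium hydroxide, [K+].[OH-]
Why: Saponification of the di-ortho-substituted ester by poorly solvated hydroxide in hot aqueous DMSO; the benzyl ethers are base-stable and the fully O-protected acid does not decarboxylate on acidification.

**Step 10**
Reactants: 16 2,4-bis(benzyloxy)-3,6-dimethylbenzoic acid; 14 methyl 4-hydroxy-2-methoxy-3,5,6-trimethylbenzoate
Product: 18 methyl 4-{[2,4-bis(benzyloxy)-3,6-dimethylbenzoyl]oxy}-2-methoxy-3,5,6-trimethylbenzoate, via mixed anhydride 17 (not isolated)
Conditions: TFAA (3 equiv), toluene, 0 °C to rt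
Reagents that add atoms: none
Why: Mixed-anhydride esterification, in which TFAA turns the 2,6-disubstituted acid into an acylium-like electrophile that O-acylates the hindered phenol, an established way to forge fully substituted depside bonds.

**Step 11**
Reactants: 18 methyl 4-{[2,4-bis(benzyloxy)-3,6-dimethylbenzoyl]oxy}-2-methoxy-3,5,6-trimethylbenzoate
Product: 19 methyl 4-[(2,4-dihydroxy-3,6-dimethylbenzoyl)oxy]-2-methoxy-3,5,6-trimethylbenzoate
Conditions: H2 (1 atm), 10% Pd/C, EtOAc, rt
Reagents that add atoms: none
Why: Hydrogenolysis of both benzyl aryl ethers leaves the aryl ester, methyl ester and methyl ether intact, and no halogen is yet present to be lost.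

**Step 12**
Reactants: 19 methyl 4-[(2,4-dihydroxy-3,6-dimethylbenzoyl)oxy]-2-methoxy-3,5,6-trimethylbenzoate
Product: 20 methyl 4-[(5-chloro-2,4-dihydroxy-3,6-dimethylbenzoyl)oxy]-2-methoxy-3,5,6-trimethylbenzoate
Conditions: SO2Cl2 (1.05 equiv), Et2O, 0 °C
Reagents that add atoms: sulfuryl chloride, O=S(=O)(Cl)Cl
Why: Electrophilic aromatic chlorination at the only aromatic C–H of the molecule (ortho to the 4-OH and para to the 2-OH of ring A), while the fully substituted, ester-deactivated ring B cannot react.

## Compound list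

1 | dimethyl malonate | COC(=O)CC(=O)OC | starting material
2 | (E)-hex-4-en-3-one | CCC(=O)/C=C/C | starting material
3 | dimethyl 2-(4-oxohexan-2-yl)propanedioate (racemic Michael adduct) | COC(=O)C(C(=O)OC)C(C)CC(=O)CC | intermediate
4 | methyl 3,6-dimethyl-2,4-dioxocyclohexane-1-carboxylate (diastereomer mixture, largely enolised) | COC(=O)C1C(C)CC(=O)C(C)C1=O | intermediate
5 | methyl 3-chloro-3,6-dimethyl-2,4-dioxocyclohexane-1-carboxylate (stereoisomer mixture) | COC(=O)C1C(C)CC(=O)C(C)(Cl)C1=O | intermediate
6 | methyl 5-chloro-3,6-dimethyl-2,4-dioxocyclohexane-1-carboxylate (stereoisomer mixture) | COC(=O)C1C(C)C(Cl)C(=O)C(C)C1=O | intermediate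
7 | methyl 2,4-dihydroxy-3,6-dimethylbenzoate | COC(=O)c1c(C)cc(O)c(C)c1O | intermediate
8 | methyl 5-[chloro(methoxy)methyl]-2,4-dihydroxy-3,6-dimethylbenzoate (racemic) | COC(=O)c1c(C)c(C(Cl)OC)c(O)c(C)c1O | intermediate
9 | methyl 5-formyl-2,4-dihydroxy-3,6-dimethylbenzoate | COC(=O)c1c(C)c(C=O)c(O)c(C)c1O | intermediate
10 | methyl 2,4-dihydroxy-5-(hydroxymethyl)-3,6-dimethylbenzoate | COC(=O)c1c(C)c(CO)c(O)c(C)c1O | intermediate
11 | methyl 2,4-dihydroxy-3,5,6-trimethylbenzoate | COC(=O)c1c(C)c(C)c(O)c(C)c1O | intermediate
12 | methyl 4-(benzyloxy)-2-hydroxy-3,5,6-trimethylbenzoate | COC(=O)c1c(C)c(C)c(OCc2ccccc2)c(C)c1O | intermediate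
13 | methyl 4-(benzyloxy)-2-methoxy-3,5,6-trimethylbenzoate | COC(=O)c1c(C)c(C)c(OCc2ccccc2)c(C)c1OC | intermediate
14 | methyl 4-hydroxy-2-methoxy-3,5,6-trimethylbenzoate | COC(=O)c1c(C)c(C)c(O)c(C)c1OC | intermediate
15 | methyl 2,4-bis(benzyloxy)-3,6-dimethylbenzoate | COC(=O)c1c(C)cc(OCc2ccccc2)c(C)c1OCc1ccccc1 | intermediate
16 | 2,4-bis(benzyloxy)-3,6-dimethylbenzoic acid | OC(=O)c1c(C)cc(OCc2ccccc2)c(C)c1OCc1ccccc1 | intermediate
17 | 2,4-bis(benzyloxy)-3,6-dimethylbenzoic trifluoroacetic anhydride | O=C(OC(=O)C(F)(F)F)c1c(C)cc(OCc2ccccc2)c(C)c1OCc1ccccc1 | intermediate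
18 | methyl 4-{[2,4-bis(benzyloxy)-3,6-dimethylbenzoyl]oxy}-2-methoxy-3,5,6-trimethylbenzoate | COC(=O)c1c(C)c(C)c(OC(=O)c2c(C)cc(OCc3ccccc3)c(C)c2OCc2ccccc2)c(C)c1OC | intermediate
19 | methyl 4-[(2,4-dihydroxy-3,6-dimethylbenzoyl)oxy]-2-methoxy-3,5,6-trimethylbenzoate | COC(=O)c1c(C)c(C)c(OC(=O)c2c(C)cc(O)c(C)c2O)c(C)c1OC | intermediate
20 | methyl 4-[(5-chloro-2,4-dihydroxy-3,6-dimethylbenzoyl)oxy]-2-methoxy-3,5,6-trimethylbenzoate (CNP0231767.0) | COC(=O)c1c(C)c(C)c(OC(=O)c2c(C)c(Cl)c(O)c(C)c2O)c(C)c1OC | target

## Step count and risks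

Total steps: 12. Longest linear sequence: 10 steps (1, 2, 3, 4, 5, 6, 7, 10, 11, 12); the ring A branch (steps 8 and 9) joins at step 10.

**Step 2 (aromatisation with one equivalent of chlorinating agent).** The chloro dione can pass positive chlorine to product 7, giving some ring-chlorinated arene and returning dione 4. The fallback sets out from 4 and over-halogenates on purpose. Br2 (2.2 equiv) in AcOH, rt then 60 °C, aromatises the ring and brominates its single free position to give crystalline methyl 5-bromo-2,4-dihydroxy-3,6-dimethylbenzoate F1. Hydrogenolysis of the C–Br bond (H2, 10% Pd/C, NaOAc, MeOH, rt) then comes back to the route at 7.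

**Step 9 (saponification of the di-ortho-substituted ester).** Hydroxide may fail to reach the shielded carbonyl. The fallback sets out from 15 and changes the oxidation level instead of attacking with hydroxide. LiAlH4 in THF at reflux gives [2,4-bis(benzyloxy)-3,6-dimethylphenyl]methanol F2. MnO2 in CH2Cl2 gives 2,4-bis(benzyloxy)-3,6-dimethylbenzaldehyde F3. Pinnick oxidation (NaClO2, NaH2PO4, 2-methylbut-2-ene, t-BuOH/H2O) then comes back to the route at 16.

**Step 10 (coupling of two hindered partners).** The mixed anhydride may C-acylate the free position of a second acid molecule or merely trifluoroacetylate 14. The fallback sets out from 16 and uses a preformed acyl chloride with a preformed phenoxide. (COCl)2 with cat. DMF in CH2Cl2 at rt gives 2,4-bis(benzyloxy)-3,6-dimethylbenzoyl chloride F4. Separately, 14 and NaH in THF at 0 °C give sodium 3-methoxy-4-(methoxycarbonyl)-2,5,6-trimethylphenolate F5. Combining the two at 0 °C to rt comes back to the route at 18.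

## Further compounds

F1 | step 2 | methyl 5-bromo-2,4-dihydroxy-3,6-dimethylbenzoate | COC(=O)c1c(C)c(Br)c(O)c(C)c1O
F2 | step 9 | [2,4-bis(benzyloxy)-3,6-dimethylphenyl]methanol | OCc1c(C)cc(OCc2ccccc2)c(C)c1OCc1ccccc1
F3 | step 9 | 2,4-bis(benzyloxy)-3,6-dimethylbenzaldehyde | O=Cc1c(C)cc(OCc2ccccc2)c(C)c1OCc1ccccc1
F4 | step 10 | 2,4-bis(benzyloxy)-3,6-dimethylbenzoyl chloride | O=C(Cl)c1c(C)cc(OCc2ccccc2)c(C)c1OCc1ccccc1
F5 | step 10 | sodium 3-methoxy-4-(methoxycarbonyl)-2,5,6-trimethylphenolate | [Na+].[O-]c1c(C)c(OC)c(C(=O)OC)c(C)c1C
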